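**Assumption:** bisabolane numbering is used (C1 = C(Cl)Me, C2 = CHBr, C4 = ring CH, C7 = quaternary O‑carbon, C10 = CHBr of the oxane). The target SMILES is (1R,2R,4R,7R,10S); with the C4 substituent equatorial, Br and Cl are trans‑diequatorial.

## Retrosynthetic overview

1. Deoxycaespitol ⇒ cyclohexene 12 (alkene reduction) ⇒ acyclic diene 11 by C5=C6 ring‑closing metathesis; the carbocycle is closed last, after all five stereocentres exist.
2. Why not the bisabolol route: anti‑addition of Br/Cl to a 4‑substituted 1‑methylcyclohexene opens diaxially and gives the (1S,2S) diastereomer, not the diequatorial target. C1/C2 are therefore set on an acyclic (Z)‑allylic alcohol by catalyst‑controlled anti‑bromochlorination (key step).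
3. The (Z)‑allylic alcohol 8 ⇒ sp3–sp2 Negishi coupling of alkyl iodide 5 with (Z)‑3‑iodo‑2‑methylallyl alcohol 7.
4. Bromo‑oxane (first ring) ⇒ 6‑endo bromoetherification of tertiary alcohol 3; a chair transition state sets C10 relative to C7.
5. C7 and C4 ⇒ Sharpless epoxidation of nerol, then anti SN2 opening with a vinyl cuprate. Ring order: oxane first, cyclohexane last.

## Route

**Step 1**
Reactants: 1, nerol
Product: 2, (2S,3R)‑2,3‑epoxynerol
Conditions: Ti(OiPr)4 (5 mol%), L‑(+)‑DET (7 mol%), t‑BuOOH, 4 Å MS, CH2Cl2, −20 °C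
Reagents that add atoms: tert‑butyl hydroperoxide, CC(C)(C)OO (adds O)
Why: Sharpless asymmetric epoxidation of the (Z)‑allylic alcohol; the L‑tartrate gives the 2S,3R epoxide, which fixes C7 (R) and the C4 precursor, and the remote 6,7‑alkene is not an allylic alcohol so it is untouched.

**Step 2**
Reactants: 2
Product: 3, (2R,3R)‑2‑ethenyl‑3,7‑dimethyloct‑6‑ene‑1,3‑diol
Conditions: vinylMgBr (3 equiv), CuI (15 mol%), THF, −30 → 0 °C; NaIO4 work‑up to remove any 1,2‑diol
Reagents that add atoms: vinylmagnesium bromide, C=C[Mg]Br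
Why: Cu‑catalysed SN2 opening of a 3,3‑disubstituted 2,3‑epoxy alcohol occurs at the less hindered C2 with inversion, which sets C4 (R in the final numbering) next to the untouched C7–O bond.

**Step 3**
Reactants: 3
Product: 4, (2R)‑2‑[(2R,5S)‑5‑bromo‑2,6,6‑trimethyloxan‑2‑yl]but‑3‑en‑1‑ol
Conditions: TBCO (1.1 equiv), MeNO2, 0 °C → rt
Reagents that add atoms: 2,4,4,6‑tetrabromocyclohexa‑2,5‑dienone, O=C1C(Br)=CC(Br)(Br)C=C1Br (adds Br)
Why: bromoetherification in which the tertiary OH attacks the tertiary end of the bromonium (Markovnikov, 6‑endo, anti) through a chair with the branched C7 substituent equatorial and CH3 axial, so Br ends equatorial (C10 = S); the terminal vinyl is far less nucleophilic and the primary OH cannot reach.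

**Step 4**
Reactants: 4
Product: 5, (2R,5S)‑5‑bromo‑2‑[(2S)‑1‑iodobut‑3‑en‑2‑yl]‑2,6,6‑trimethyloxane
Conditions: I2, PPh3, imidazole, CH2Cl2, 0 °C → rt
Reagents that add atoms: iodine, II
Why: Appel‑type (Garegg–Samuelsson) iodination of the only hydroxyl; no stereocentre is touched (the C4 descriptor changes by CIP only) and the hindered secondary bromide is inert.

**Step 5**
Reactants: 6, propargyl alcohol
Product: 7, (2Z)‑3‑iodo‑2‑methylprop‑2‑en‑1‑ol
Conditions: MeMgBr (2.5 equiv), CuI (10 mol%), Et2O, −10 °C → rt; then I2, −40 → 0 °C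
Reagents that add atoms: methylmagnesium bromide, C[Mg]Br; iodine, II
Why: Duboudin anti‑carbomagnesiation via the chelated magnesium alkoxide gives a cyclic vinylmagnesium, and iodinolysis with retention gives only the Z isomer (I cis to CH2OH).

**Step 6**
Reactants: 5 and 7
Product: 8, (2Z,5S)‑5‑[(2R,5S)‑5‑bromo‑2,6,6‑trimethyloxan‑2‑yl]‑2‑methylhepta‑2,6‑dien‑1‑ol
Conditions: 5, Zn dust/LiCl, THF, 30 °C; then 7 (as Na alkoxide, NaH), PdCl2(dppf) (5 mol%), THF, rt
Reagents that add atoms: none (both fragments are numbered reactants)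
Why: Negishi sp3–sp2 coupling with retention of vinyl iodide geometry delivers the Z trisubstituted alkene; zinc inserts into the primary C–I bond rather than the hindered secondary C–Br, and masking the OH as its alkoxide avoids protonating the alkylzinc.

**Step 7 (key step)**
Reactants: 8
Product: 9, (2R,3R,5S)‑3‑bromo‑5‑[(2R,5S)‑5‑bromo‑2,6,6‑trimethyloxan‑2‑yl]‑2‑chloro‑2‑methylhept‑6‑en‑1‑ol
Conditions: NBS (1.1 equiv), ClTi(OiPr)3 (1.1 equiv), chiral tridentate Schiff‑base ligand (20 mol%; antipode chosen for the 2R,3R product), hexanes, −20 °C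
Reagents that add atoms: N‑bromosuccinimide, O=C1CCC(=O)N1Br (adds Br); chlorotitanium triisopropoxide, CC(C)O[Ti](Cl)(OC(C)C)OC(C)C (adds Cl)
Why: Ti/Schiff‑base catalysed enantioselective bromochlorination of allylic alcohols (Burns‑type); Br+ adds to the CH carbon and Ti‑bound chloride opens anti at the tertiary carbon (Markovnikov), so the Z alkene gives the (2R,3R) pair that becomes ring‑trans C1(R)/C2(R) under catalyst control, with no diaxial‑opening constraint because the substrate is acyclic, and the monosubstituted vinyl is inert.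

**Step 8**
Reactants: 9
Product: 10, (2R,3R,5S)‑3‑bromo‑5‑[(2R,5S)‑5‑bromo‑2,6,6‑trimethyloxan‑2‑yl]‑2‑chloro‑2‑methylhept‑6‑enal
Conditions: Dess–Martin periodinane, NaHCO3, CH2Cl2, 0 °C → rt
Reagents that add atoms: none
Why: Dess–Martin oxidation of the primary alcohol; the α‑carbon is quaternary (no α‑H), so the α‑chloro aldehyde cannot epimerise or eliminate.

**Step 9**
Reactants: 10
Product: 11, (2R,5S)‑5‑bromo‑2‑[(3S,5R,6R)‑5‑bromo‑6‑chloro‑6‑methylocta‑1,7‑dien‑3‑yl]‑2,6,6‑trimethyloxane
Conditions: Ph3PCH3Br, KHMDS, THF, −78 → 0 °C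
Reagents that add atoms: methylenetriphenylphosphorane, C=P(c1ccccc1)(c1ccccc1)c1ccccc1 (adds CH2)
Why: Wittig methylenation of a non‑enolisable, highly electrophilic aldehyde at low temperature; the resulting CH2=CH–C(Cl)(Me)–CHBr unit is the same tertiary allylic chloride motif found in isolable halogenated monoterpenes.

**Step 10**
Reactants: 11
Product: 12, (2R,5S)‑5‑bromo‑2‑[(1S,4R,5R)‑5‑bromo‑4‑chloro‑4‑methylcyclohex‑2‑en‑1‑yl]‑2,6,6‑trimethyloxane
Conditions: Grubbs II (5 mol%), 1,4‑benzoquinone (10 mol%), CH2Cl2 (5 mM), 40 °C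
Reagents that add atoms: none (ethylene is lost)
Why: ring‑closing metathesis of a 1,7‑diene to a cyclohexene forms the C5=C6 bond between two CH carbons, so the ring closes without touching any stereocentre; benzoquinone suppresses Ru–H alkene migration.

**Step 11**
Reactants: 12
Product: 13, deoxycaespitol, (2R,5S)‑5‑bromo‑2‑[(1R,3R,4R)‑3‑bromo‑4‑chloro‑4‑methylcyclohexyl]‑2,6,6‑trimethyloxane
Conditions: 2‑nitrobenzenesulfonylhydrazide (excess), Et3N, CH2Cl2, rt
Reagents that add atoms: none (adds H2 only)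
Why: diimide reduction of the cis‑disubstituted ring alkene is metal‑free, so the C–Br, tertiary C–Cl and allylic C–Cl bonds are not hydrogenolysed and no stereocentre is affected.

Enantiopurity note: the minor enantiomer from Step 1 becomes a diastereomer after the catalyst‑controlled Step 7 and is removed by chromatography.

## Compound list

1 | nerol, (2Z)‑3,7‑dimethylocta‑2,6‑dien‑1‑ol | CC(C)=CCC/C(C)=C\CO | starting material
2 | (2S,3R)‑2,3‑epoxynerol | CC(C)=CCC[C@@]1(C)O[C@H]1CO | intermediate
3 | (2R,3R)‑2‑ethenyl‑3,7‑dimethyloct‑6‑ene‑1,3‑diol | CC(C)=CCC[C@@](C)(O)[C@H](C=C)CO | intermediate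
4 | (2R)‑2‑[(2R,5S)‑5‑bromo‑2,6,6‑trimethyloxan‑2‑yl]but‑3‑en‑1‑ol | CC1(C)O[C@@](C)([C@H](C=C)CO)CC[C@@H]1Br | intermediate
5 | (2R,5S)‑5‑bromo‑2‑[(2S)‑1‑iodobut‑3‑en‑2‑yl]‑2,6,6‑trimethyloxane | CC1(C)O[C@@](C)([C@H](C=C)CI)CC[C@@H]1Br | intermediate
6 | propargyl alcohol | C#CCO | starting material
7 | (2Z)‑3‑iodo‑2‑methylprop‑2‑en‑1‑ol | I/C=C(C)\CO | intermediate
8 | (2Z,5S)‑5‑[(2R,5S)‑5‑bromo‑2,6,6‑trimethyloxan‑2‑yl]‑2‑methylhepta‑2,6‑dien‑1‑ol | CC1(C)O[C@@](C)([C@H](C=C)C/C=C(C)\CO)CC[C@@H]1Br | intermediate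
9 | (2R,3R,5S)‑3‑bromo‑5‑[(2R,5S)‑5‑bromo‑2,6,6‑trimethyloxan‑2‑yl]‑2‑chloro‑2‑methylhept‑6‑en‑1‑ol | CC1(C)O[C@@](C)([C@H](C=C)C[C@@H](Br)[C@](C)(Cl)CO)CC[C@@H]1Br | intermediate
10 | (2R,3R,5S)‑3‑bromo‑5‑[(2R,5S)‑5‑bromo‑2,6,6‑trimethyloxan‑2‑yl]‑2‑chloro‑2‑methylhept‑6‑enal | CC1(C)O[C@@](C)([C@H](C=C)C[C@@H](Br)[C@](C)(Cl)C=O)CC[C@@H]1Br | intermediate
11 | (2R,5S)‑5‑bromo‑2‑[(3S,5R,6R)‑5‑bromo‑6‑chloro‑6‑methylocta‑1,7‑dien‑3‑yl]‑2,6,6‑trimethyloxane | CC1(C)O[C@@](C)([C@H](C=C)C[C@@H](Br)[C@](C)(Cl)C=C)CC[C@@H]1Br | intermediate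
12 | (2R,5S)‑5‑bromo‑2‑[(1S,4R,5R)‑5‑bromo‑4‑chloro‑4‑methylcyclohex‑2‑en‑1‑yl]‑2,6,6‑trimethyloxane | CC1(C)O[C@@](C)([C@@H]2C=C[C@@](C)(Cl)[C@H](Br)C2)CC[C@@H]1Br | intermediate
13 | deoxycaespitol | CC1(C)O[C@@](C)([C@@H]2CC[C@@](C)(Cl)[C@H](Br)C2)CC[C@@H]1Br | target

## Summary

Total steps: 11. Longest linear sequence: 10 (nerol → 13; Steps 1–4 and 6–11).

Three steps most likely to fail, each with an approach‑changing fallback:

- **Step 7 (bromochlorination).** A (Z)‑trisubstituted allylic alcohol with a bulky cis chain is an untested substrate class; the risks are low catalyst control and misplaced chloride. Fallback: couple 5 with the (E)‑vinyl iodide instead, carry out a Sharpless epoxidation of the (E)‑allylic alcohol, then a stereospecific double inversion (chloride at the tertiary epoxide carbon, then invertive deoxybromination of the secondary alcohol). Two inversions on the trans‑epoxide give the same (2R,3R) bromochloride as anti‑addition to the Z alkene.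
- **Step 3 (bromoetherification).** 5‑exo oxolane formation and the C10 epimer will compete, and yields for this type of closure are typically modest. Fallback: make C10 reagent‑controlled. Shi epoxidation of the 6,7‑alkene of 3 (D‑fructose‑derived ketone, (R)‑epoxide), then bromide opening at the secondary carbon with inversion (Li2NiBr4) to the (S)‑bromohydrin, then acid‑promoted closure through the stereodefined bromonium.
- **Step 10 (RCM through the tertiary allylic chloride, with Steps 9 and 11).** Ionisation or allylic transposition of the chloride under Ru and heat, or slow closure of two hindered vinyls, could erode the material. Fallback: close C5=C6 by a low‑temperature intramolecular Wittig instead. Ozonolyse the C4 vinyl of 9 (its only alkene), reduce, convert to the iodide and then the phosphonium salt, oxidise C6–OH and cyclise with base, so no Ru or heating touches the allylic chloride.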